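## Retrosynthetic overview

Terpene numbering: C1 is the ArCH2 carbon. C11 is the quaternary ring carbon bearing the side chain, and C16 is the exocyclic methylene on C11 in the precursor.

1. Jaspic acid ⇐ ester hydrolysis and desilylation ⇐ deoxygenation of a stereo-directing C9 carbinol ⇐ ArBr→ArCO2Me carbonylation ⇐ bicyclic alcohol **17**.
2. Key disconnection: the C6–C11 and C2–C7 bonds of **17**. Co–H hydrogen-atom transfer (HAT) to the C11 methylene of triene **16** gives a tertiary C11 radical. This cyclises 6-endo onto C6=C7 (ring A), then the tertiary C7 radical cyclises 6-endo onto C2=C3 (ring B). Radical termination by HAT gives the Δ3 alkene.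
3. **16** ⇐ Brown asymmetric allylation of aldehyde **15** with the 2-alkylallylborane from **5**. This installs the C9 carbinol, which fixes the chair and the absolute sense of the cascade.
4. **15** ⇐ 4-bromophenol and isoprene monoepoxide (C1–C4), allyl Grignard (C5–C7), and isoprenol by cross-metathesis (C7–C9). The right-hand allyl chloride comes from 3-chloro-2-(chloromethyl)propene and allyl Grignard, followed by cross-metathesis.

Assumption: the aryl TBS ether and aryl bromide survive the radical steps, and the minor (Z)-isomers from steps 5 and 8 are removed by AgNO3–silica chromatography.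

## Forward route

**Step 1**
Reactants: **1** 3-chloro-2-(chloromethyl)prop-1-ene; **2** allylmagnesium bromide
Product: **3** 2-(chloromethyl)hexa-1,5-diene
Conditions: CuI (5 mol%), THF, –20 °C → rt (3 equiv of 1)
Reagents that add atoms: none
Why: Cu-catalysed Grignard SN2 alkylation of a symmetric bis-allylic chloride; SN2 and SN2′ give the same product, and excess 1 suppresses double substitution.

**Step 2**
Reactants: **3**; **4** 2-methylbut-2-ene
Product: **5** 2-(chloromethyl)-6-methylhepta-1,5-diene
Conditions: Grubbs II (3 mol%), 4 (10 equiv), CH2Cl2, 40 °C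
Reagents that add atoms: none
Why: Cross-metathesis converts the monosubstituted alkene into the prenyl terminus while the hindered 1,1-disubstituted alkene is left alone.

**Step 3**
Reactant: **6** 4-bromophenol
Product: **7** 4-bromo-2-iodophenol
Conditions: NIS, TsOH (cat.), CH2Cl2, 0 °C → rt
Reagents that add atoms: N-iodosuccinimide, O=C1CCC(=O)N1I
Why: Electrophilic aromatic iodination goes ortho to OH because the para position is blocked.

**Step 4**
Reactant: **7**
Product: **8** tert-butyl(4-bromo-2-iodophenoxy)dimethylsilane
Conditions: TBSCl, imidazole, DMF, rt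
Reagents that add atoms: TBSCl, CC(C)(C)[Si](C)(C)Cl
Why: Silyl protection of the phenol makes the aryl-Grignard steps possible.

**Step 5**
Reactants: **8**; **9** isoprene monoepoxide (2-methyl-2-vinyloxirane)
Product: **10** (E)-4-[5-bromo-2-(TBSO)phenyl]-2-methylbut-2-en-1-ol
Conditions: iPrMgCl·LiCl, THF, –20 °C; then 9, CuI (10 mol%), –20 → 0 °C
Reagents that add atoms: none
Why: Selective I/Mg exchange, then Cu-catalysed SN2′ opening of the vinyl epoxide (Grignard–vinyl epoxide coupling). This forms the ArCH2–CH= bond (C1–C2) and the E-trisubstituted C2=C3 alkene (E major).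

**Step 6**
Reactant: **10**
Product: **11** (E)-allylic bromide, BrCH2–C(Me)=CH–CH2–Ar′
Conditions: CBr4, PPh3, CH2Cl2, 0 °C
Reagents that add atoms: CBr4, BrC(Br)(Br)Br
Why: Appel bromination with no allylic transposition; the product is used crude.

**Step 7**
Reactants: **11**; **2** allylmagnesium bromide
Product: **12** (E)-triene, CH2=CH–CH2–CH2–C(Me)=CH–CH2–Ar′
Conditions: Li2CuCl4 (5 mol%), THF, –20 °C
Reagents that add atoms: none
Why: Cu-catalysed allyl–allyl SN2 coupling forms C4–C5; the E alkene is retained.

**Step 8**
Reactants: **12**; **13** isoprenol (3-methylbut-3-en-1-ol)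
Product: **14** (2E,6E)-alcohol, HOCH2CH2–C(Me)=CH–CH2CH2–C(Me)=CH–CH2–Ar′
Conditions: Hoveyda–Grubbs II (5 mol%), 13 (5 equiv), CH2Cl2, 40 °C
Reagents that add atoms: none
Why: Cross-metathesis of the terminal alkene with the 1,1-disubstituted alkene of 13 forms the trisubstituted C6=C7 bond (E:Z about 4:1) and installs C7–C9.

**Step 9**
Reactant: **14**
Product: **15** (E,E)-aldehyde, OHC–CH2–C(Me)=CH–CH2CH2–C(Me)=CH–CH2–Ar′
Conditions: DMP, NaHCO3, CH2Cl2, 0 °C
Reagents that add atoms: none
Why: Buffered Dess–Martin oxidation avoids isomerisation of the β,γ-unsaturated aldehyde into conjugation.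

**Step 10**
Reactants: **15**; **5** (as its Grignard, then the allyl-diisopinocampheylborane)
Product: **16** (S)-homoallylic alcohol, Ar′CH2CH=C(Me)CH2CH2CH=C(Me)CH2–CH(OH)–CH2–C(=CH2)–CH2CH2CH=CMe2 (E,E; C9 = S)
Conditions: 5, Mg, Et2O; then (–)-(Ipc)2BOMe, –78 °C; then 15, –78 °C; NaBO3·4H2O, THF/H2O (the (Ipc)2BOMe enantiomer is chosen to give the (S)-carbinol)
Reagents that add atoms: none (the allyl unit comes from 5)
Why: Brown asymmetric allylation proceeds through a Zimmerman–Traxler chair. It sets C9(S) and forms C10–C11 with the 1,1-disubstituted alkene. The C9 OH will sit equatorial in the cascade chair and dictates the enantiomer formed.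

**Step 11**
Reactant: **16**
Product: **17** bicyclic alcohol (trans-decalin, Δ3 alkene, C9-OH)
Conditions: Co(salen)Cl (5 mol%), PhSiH3 (20 mol%), PhMe (0.01 M), 25 °C
Reagents that add atoms: none (isomerisation)
Why: Radical polyene cycloisomerisation initiated by metal-hydride HAT (MHAT): Co–H adds H selectively to the 1,1-disubstituted C11=C16 alkene. The tertiary C11 radical then cyclises 6-endo onto C6=C7 (5-methyl-5-hexenyl pattern) through a chair with C9-OH equatorial. The resulting tertiary C7 radical cyclises 6-endo onto C2=C3. The E,E alkenes and chair–chair geometry set C6–H, C7–Me and C2–CH2Ar (trans-decalin, CH2Ar equatorial), and Co(II) removes the C4-H to give the Δ3 alkene. The C11 configuration depends only on Me versus CH2R discrimination, so the diastereomers (about 1:1 to 2:1) are separated by HPLC on AgNO3–SiO2.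
Proposed new method: MHAT-initiated two-ring radical cascade from an internal 1,1-disubstituted alkene, with Co(II)-mediated desaturative termination. It follows Co–H radical cycloisomerisation of dienes and Ti(III) radical polyene cyclisations.

**Step 12**
Reactant: **17**
Product: **18** methyl ester
Conditions: Pd(OAc)2, dppf, CO (10 atm), Et3N, MeOH/DMF, 100 °C
Reagents that add atoms: carbon monoxide [C-]#[O+]; methanol CO
Why: Pd-catalysed alkoxycarbonylation of the aryl bromide; it is done before the tin hydride step so the ArBr is not reduced.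

**Step 13**
Reactant: **18**
Product: **19** C9 methyl xanthate
Conditions: NaH, CS2, THF, 0 °C; then MeI
Reagents that add atoms: carbon disulfide S=C=S; iodomethane CI
Why: Barton–McCombie activation; the configuration at C9 is retained.

**Step 14**
Reactant: **19**
Product: **20** deoxygenated methyl ester, TBS ether
Conditions: Bu3SnH (5 equiv, 0.25 M), AIBN, PhMe, 90 °C
Reagents that add atoms: none
Why: Barton–McCombie radical deoxygenation removes the directing oxygen; the high Bu3SnH concentration outcompetes 6-exo capture of the C9 radical by the axial prenyl alkene, and C9 becomes CH2 so no stereocentre is affected.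

**Step 15**
Reactant: **20**
Product: **21** jaspic acid
Conditions: LiOH·H2O, THF/MeOH/H2O, 60 °C; then TBAF, THF; 1 M HCl
Reagents that add atoms: water, O
Why: Ester saponification and aryl-silyl cleavage liberate the 4-hydroxybenzoic acid; no stereocentre is touched.

## Compound list

| # | Name | SMILES | Role |
|---|---|---|---|
| 1 | 3-chloro-2-(chloromethyl)prop-1-ene | C=C(CCl)CCl | starting material |
| 2 | allylmagnesium bromide | C=CC[Mg]Br | starting material |
| 3 | 2-(chloromethyl)hexa-1,5-diene | C=CCCC(=C)CCl | intermediate |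
| 4 | 2-methylbut-2-ene | CC=C(C)C | starting material |
| 5 | 2-(chloromethyl)-6-methylhepta-1,5-diene | CC(C)=CCCC(=C)CCl | intermediate |
| 6 | 4-bromophenol | Oc1ccc(Br)cc1 | starting material |
| 7 | 4-bromo-2-iodophenol | Oc1ccc(Br)cc1I | intermediate |
| 8 | tert-butyl(4-bromo-2-iodophenoxy)dimethylsilane | CC(C)(C)[Si](C)(C)Oc1ccc(Br)cc1I | intermediate |
| 9 | 2-methyl-2-vinyloxirane (isoprene monoepoxide) | C=CC1(C)CO1 | starting material |
| 10 | (E)-4-[5-bromo-2-(TBSO)phenyl]-2-methylbut-2-en-1-ol | OC/C(C)=C/Cc1cc(Br)ccc1O[Si](C)(C)C(C)(C)C | intermediate |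
| 11 | allylic bromide of 10 | BrC/C(C)=C/Cc1cc(Br)ccc1O[Si](C)(C)C(C)(C)C | intermediate |
| 12 | (E)-triene (aryl-homogeranyl terminal alkene) | C=CCC/C(C)=C/Cc1cc(Br)ccc1O[Si](C)(C)C(C)(C)C | intermediate |
| 13 | isoprenol | C=C(C)CCO | starting material |
| 14 | (E,E)-alcohol | OCC/C(C)=C/CC/C(C)=C/Cc1cc(Br)ccc1O[Si](C)(C)C(C)(C)C | intermediate |
| 15 | (E,E)-aldehyde | O=CC/C(C)=C/CC/C(C)=C/Cc1cc(Br)ccc1O[Si](C)(C)C(C)(C)C | intermediate |
| 16 | (S)-homoallylic alcohol (cascade precursor) | CC(C)=CCCC(=C)C[C@H](O)C/C(C)=C/CC/C(C)=C/Cc1cc(Br)ccc1O[Si](C)(C)C(C)(C)C | intermediate |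
| 17 | bicyclic C9-alcohol, aryl bromide, TBS ether | CC(C)=CCC[C@@]1(C)C[C@H](O)C[C@]2(C)[C@@H](Cc3cc(Br)ccc3O[Si](C)(C)C(C)(C)C)C(C)=CC[C@@H]12 | intermediate |
| 18 | methyl ester of 17 | CC(C)=CCC[C@@]1(C)C[C@H](O)C[C@]2(C)[C@@H](Cc3cc(C(=O)OC)ccc3O[Si](C)(C)C(C)(C)C)C(C)=CC[C@@H]12 | intermediate |
| 19 | C9 methyl xanthate | CC(C)=CCC[C@@]1(C)C[C@H](OC(=S)SC)C[C@]2(C)[C@@H](Cc3cc(C(=O)OC)ccc3O[Si](C)(C)C(C)(C)C)C(C)=CC[C@@H]12 | intermediate |
| 20 | deoxygenated methyl ester, TBS ether | CC(C)=CCC[C@@]1(C)CCC[C@]2(C)[C@@H](Cc3cc(C(=O)OC)ccc3O[Si](C)(C)C(C)(C)C)C(C)=CC[C@@H]12 | intermediate |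
| 21 | jaspic acid | CC(C)=CCC[C@@]1(C)CCC[C@]2(C)[C@@H](Cc3cc(C(=O)O)ccc3O)C(C)=CC[C@@H]12 | target |

## Totals

Total steps: 15, of which steps 1–2 are a parallel branch to 5. Longest linear sequence: 13 (steps 3–15, from 4-bromophenol).

## Three steps most likely to fail

1. **Step 11 (cascade).** The C11 configuration is set only by Me versus CH2R discrimination, and the 1,3-diaxial Me/side-chain strain in the product, plus 5-exo leakage, can reduce the yield of trans-decalin. Fallback: a stepwise polar route. Cu-catalysed asymmetric conjugate addition of homoprenylMgBr to 3-methylcyclohexenone sets the quaternary centre. Robinson annulation with methyl vinyl ketone follows, then cuprate angular methylation, enolate benzylation with an ArCH2Br fragment, and MeLi addition/dehydration to the Δ3 alkene.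
2. **Step 8 (cross-metathesis).** Yield and E/Z selectivity are uncertain, and the Grubbs catalyst can scramble the existing trisubstituted alkenes. Fallback: build C6=C7 by Zr-catalysed carboalumination of a terminal alkyne, then Cu-catalysed allylation, or use an E-selective Horner–Wadsworth–Emmons/DIBAL homologation.
3. **Step 14 (radical deoxygenation).** The C9 radical sits 1,3-diaxial to the prenyl alkene and may cyclise 6-exo to a bicyclo[3.3.1] product. Fallback: non-radical removal. Burgess dehydration of the C9 alcohol, then chemoselective diimide reduction of the new disubstituted ring alkene in the presence of the trisubstituted alkenes.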